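**Assumptions.** (R)-Pent-1-en-3-ol, allyl methoxymethyl ether, (−)-Ipc2BOMe and (−)-Ipc2B(allyl) (both from (+)-α-pinene) are taken as catalogue items. Carbons are numbered C1–C15 along the chain: C1≡C2, C3=C4, C6–Cl, C7–O–C13, C9/C10 OAc, C11=C12.

## Retrosynthetic overview

1. Side chain last: Z-enyne by cross-metathesis on a C3=C4 terminal alkene, C6–Cl by inversion of a (6S)-alcohol, C5–C6 by allylboration of a C6 aldehyde.
2. The oxocene (the only ring of the target) is closed late by ring-closing metathesis at C11=C12 of an acyclic diene that already carries C7, C9, C10 and C13.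
3. Key disconnection C9–C10: the C9 aldehyde is attacked by a boron-bound α-alkoxyallyl carbanion equivalent (metalated allyl methoxymethyl ether). C10, formally the carbonyl carbon of acrolein, therefore reacts as a donor; both carbinol centres are set in one step and the new hydroxyl ejects the auxiliary by lactonisation.
4. C7 comes from auxiliary-controlled glycolate alkylation with prenyl bromide (a masked CH2–CHO); C13 is bought in as (R)-pent-1-en-3-ol.
5. Ring order: no ring of the target exists before step 9; the γ-lactone of steps 5–6 is only a relay and is opened in step 7.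

## Route

**Step 1**
Reactants: 1 (R)-pent-1-en-3-ol; 2 bromoacetic acid
Product: 3 2-{[(3R)-pent-1-en-3-yl]oxy}acetic acid
Conditions: NaH (2.5 equiv), THF, 0 °C → rt; aq HCl work-up
Reagents that add atoms: none
Why: Williamson ether synthesis, in which the sodium alkoxide of 1 displaces bromide from sodium bromoacetate at a primary carbon, so the C13 stereocentre is carried over untouched.

**Step 2**
Reactants: 3 2-{[(3R)-pent-1-en-3-yl]oxy}acetic acid; 4 (S)-4-benzyloxazolidin-2-one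
Product: 6 (S)-4-benzyl-3-(2-{[(3R)-pent-1-en-3-yl]oxy}acetyl)oxazolidin-2-one, via mixed pivalic anhydride 5 (not isolated)
Conditions: PivCl, Et3N, THF, −20 °C; then LiCl, 4, −20 °C → rt
Reagents that add atoms: none
Why: N-acylation of the oxazolidinone through the mixed anhydride (LiCl/Et3N acyl transfer) is the standard entry to glycolyl imides and creates no stereocentre.

**Step 3**
Reactants: 6 glycolyl imide; 7 1-bromo-3-methylbut-2-ene (prenyl bromide)
Product: 9 (S)-4-benzyl-3-[(2R)-5-methyl-2-{[(3R)-pent-1-en-3-yl]oxy}hex-4-enoyl]oxazolidin-2-one, via sodium enolate 8 (not isolated)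
Conditions: NaN(SiMe3)2, THF, −78 °C; then 7 (3 equiv), −78 → −45 °C
Reagents that add atoms: none
Why: Evans-type asymmetric alkylation of the chelated sodium (Z)-glycolate enolate, in which prenyl bromide approaches the face opposite the benzyl group and sets C7 as R, the prenyl group serving as a masked CH2–CHO.

**Step 4**
Reactants: 9 prenylated imide
Product: 11 (S)-4-benzyl-3-[(2R)-4-oxo-2-{[(3R)-pent-1-en-3-yl]oxy}butanoyl]oxazolidin-2-one, via secondary ozonide 10 (not isolated)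
Conditions: O3, CH2Cl2, Sudan Red 7B (indicator), −78 °C; then PPh3, −78 °C → rt; used crude
Reagents that add atoms: ozone, [O-][O+]=O
Why: Chemoselective ozonolysis, since the electron-rich trisubstituted alkene reacts far faster than the monosubstituted vinyl group deactivated by the adjacent ether oxygen (dye end-point), and reductive work-up gives the C9 aldehyde.

**Step 5 (key step)**
Reactants: 11 aldehyde imide; 12 3-(methoxymethoxy)prop-1-ene
Product: 15 (3R,5R)-5-[(1R)-1-(methoxymethoxy)prop-2-en-1-yl]-3-{[(3R)-pent-1-en-3-yl]oxy}oxolan-2-one, via alkoxyallylborane 13 (not isolated), via hydroxy imide 14 (not isolated)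
Conditions: 12, s-BuLi, THF, −78 °C; (−)-Ipc2BOMe; BF3·OEt2; then 11, −78 °C, 3 h; 3 M aq NaOAc, 30% H2O2, rt; then Et3N, DMAP (cat.), CH2Cl2, rt
Reagents that add atoms: none
Why: Brown (Z)-γ-alkoxyallylboration followed by lactonisation, in which the metalated allyl ether acts as an α-alkoxyallyl carbanion (a d1 donor at the carbon that would be the electrophilic carbonyl of acrolein) and attacks the C9 aldehyde through a chair six-membered transition state; the Z-alkoxy group gives the syn 9,10-relationship, the isopinocampheyl groups direct attack to the Si face (9R,10R), and the freed γ-hydroxyl then acylates itself on the imide and expels the auxiliary.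

**Step 6**
Reactants: 15 methoxymethyl lactone
Product: 16 (3R,5R)-5-[(1R)-1-hydroxyprop-2-en-1-yl]-3-{[(3R)-pent-1-en-3-yl]oxy}oxolan-2-one
Conditions: Me2BBr (2.5 equiv), CH2Cl2, −78 °C; then THF/aq NaHCO3
Reagents that add atoms: none
Why: Lewis-acid cleavage of the methoxymethyl acetal (Guindon conditions) at −78 °C leaves the lactone and the allylic ether untouched and affects no stereocentre.

**Step 7**
Reactants: 16 hydroxy lactone
Product: 17 (2R,4R,5R)-4,5-dihydroxy-N-methoxy-N-methyl-2-{[(3R)-pent-1-en-3-yl]oxy}hept-6-enamide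
Conditions: MeNH(OMe)·HCl (4 equiv), AlMe3 (4 equiv), CH2Cl2, 0 °C → rt; aq KNaC4H4O6 (potassium sodium tartrate) work-up
Reagents that add atoms: N,O-dimethylhydroxylamine hydrochloride, CNOC.Cl
Why: Weinreb aminolysis of the lactone by the aluminium amide cleaves the acyl C–O bond (any δ-lactone isomer formed in step 6 converges on the same product) and frees the C9 hydroxyl without touching a stereocentre.

**Step 8**
Reactants: 17 diol amide
Product: 18 (3R,4R,6R)-7-[methoxy(methyl)amino]-7-oxo-6-{[(3R)-pent-1-en-3-yl]oxy}hept-1-ene-3,4-diyl diacetate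
Conditions: Ac2O, pyridine, DMAP (cat.), CH2Cl2, 0 °C → rt
Reagents that add atoms: acetic anhydride, CC(=O)OC(C)=O
Why: DMAP-catalysed acetylation of both secondary alcohols installs the two acetates of the target with retention.

**Step 9**
Reactants: 18 diene diacetate
Product: 19 (2R,4R,5R,8R,Z)-8-ethyl-2-[methoxy(methyl)carbamoyl]-3,4,5,8-tetrahydro-2H-oxocine-4,5-diyl diacetate
Conditions: second-generation Grubbs catalyst RuCl2(=CHPh)(H2IMes)(PCy3) (5–10 mol%), CH2Cl2 (2 mM), 40 °C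
Reagents that add atoms: none
Why: Ring-closing metathesis to the oxocene, where the gauche O–C–C–O arrangements along C7–C10 pre-organise the diene, the eight-membered ring enforces the Z C11=C12 alkene, and no stereocentre is touched.

**Step 10**
Reactants: 19 oxocene Weinreb amide
Product: 20 (2R,4R,5R,8R,Z)-8-ethyl-2-formyl-3,4,5,8-tetrahydro-2H-oxocine-4,5-diyl diacetate
Conditions: Cp2Zr(H)Cl (1.5 equiv), THF, rt, 20 min; H2O/silica work-up; used at once
Reagents that add atoms: none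
Why: Schwartz hydrozirconation of the Weinreb amide gives a zirconated hemiaminal that collapses to the aldehyde on work-up, a reduction selective for amides over acetates that leaves C7 configured.

**Step 11**
Reactants: 20 oxocene aldehyde; 21 (−)-B-allyldiisopinocampheylborane
Product: 22 (2R,4R,5R,8R,Z)-8-ethyl-2-[(1S)-1-hydroxybut-3-en-1-yl]-3,4,5,8-tetrahydro-2H-oxocine-4,5-diyl diacetate
Conditions: 21 (1.5 equiv), Et2O, −78 °C, 2 h; 3 M aq NaOAc, 30% H2O2, rt
Reagents that add atoms: none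
Why: Brown allylboration through a chair transition state, in which the reagent attacks the Si face of the aldehyde in line with the Felkin–Anh preference of the α-alkoxy aldehyde, sets C6 as S (anti to the C7 oxygen).

**Step 12**
Reactants: 22 homoallylic alcohol
Product: 23 (2R,4R,5R,8R,Z)-2-[(1R)-1-chlorobut-3-en-1-yl]-8-ethyl-3,4,5,8-tetrahydro-2H-oxocine-4,5-diyl diacetate
Conditions: CCl4, P(n-C8H17)3, toluene, 70 °C
Reagents that add atoms: tetrachloromethane, ClC(Cl)(Cl)Cl
Why: Appel-type chlorination, in which the alkoxyphosphonium ion is displaced by chloride in an SN2 step and C6 is inverted to the required R chloride.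

**Step 13**
Reactants: 24 ethynyltri(propan-2-yl)silane; 25 bromoethene
Product: 26 (but-3-en-1-yn-1-yl)tri(propan-2-yl)silane
Conditions: PdCl2(PPh3)2 (2 mol%), CuI (4 mol%), Et3N, THF, 0 °C → rt
Reagents that add atoms: none
Why: Sonogashira coupling of the terminal alkyne with vinyl bromide gives the silyl-protected 1,3-enyne partner and involves no stereocentre.

**Step 14**
Reactants: 23 chloro alkene; 26 silyl enyne
Product: 27 (2R,4R,5R,8R,Z)-2-[(1R,3Z)-1-chloro-6-[tri(propan-2-yl)silyl]hex-3-en-5-yn-1-yl]-8-ethyl-3,4,5,8-tetrahydro-2H-oxocine-4,5-diyl diacetate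
Conditions: 26 (4 equiv), second-generation Grubbs catalyst RuCl2(=CHPh)(H2IMes)(PCy3) (10 mol%), benzene, 60 °C; Z/E isomers separated
Reagents that add atoms: none
Why: Olefin cross-metathesis of a terminal alkene with a conjugated silyl enyne, which kinetically favours the Z-enyne, while the hindered ring alkene flanked by two oxygenated carbons is a poor metathesis partner and the stereocentres are untouched.

**Step 15**
Reactants: 27 silylated enyne
Product: 28 (2R,4R,5R,8R,Z)-2-[(1R,3Z)-1-chlorohex-3-en-5-yn-1-yl]-8-ethyl-3,4,5,8-tetrahydro-2H-oxocine-4,5-diyl diacetate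
Conditions: Bu4NF, AcOH (1:1, 1.5 equiv), THF, 0 °C
Reagents that add atoms: none
Why: Fluoride-mediated protodesilylation of the alkynylsilane, buffered with acetic acid so that the acetates and the secondary chloride survive, gives the target.

## Compound list

1 | (R)-pent-1-en-3-ol | CC[C@@H](O)C=C | starting material
2 | bromoacetic acid | OC(=O)CBr | starting material
3 | 2-{[(3R)-pent-1-en-3-yl]oxy}acetic acid | CC[C@@H](OCC(=O)O)C=C | intermediate
4 | (S)-4-benzyloxazolidin-2-one | O=C1N[C@@H](Cc2ccccc2)CO1 | starting material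
5 | mixed anhydride of 3 and pivalic acid | CC[C@@H](OCC(=O)OC(=O)C(C)(C)C)C=C | intermediate (not isolated)
6 | (S)-4-benzyl-3-(2-{[(3R)-pent-1-en-3-yl]oxy}acetyl)oxazolidin-2-one | CC[C@@H](OCC(=O)N1[C@@H](Cc2ccccc2)COC1=O)C=C | intermediate
7 | 1-bromo-3-methylbut-2-ene | CC(C)=CCBr | starting material
8 | sodium (Z)-enolate of 6 | [Na+].[O-]/C(=C\O[C@H](CC)C=C)N1[C@@H](Cc2ccccc2)COC1=O | intermediate (not isolated)
9 | (S)-4-benzyl-3-[(2R)-5-methyl-2-{[(3R)-pent-1-en-3-yl]oxy}hex-4-enoyl]oxazolidin-2-one | CC[C@@H](O[C@H](CC=C(C)C)C(=O)N1[C@@H](Cc2ccccc2)COC1=O)C=C | intermediate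
10 | secondary ozonide (1,2,4-trioxolane) of the prenyl alkene of 9 | CC[C@@H](O[C@H](CC1OOC(C)(C)O1)C(=O)N1[C@@H](Cc2ccccc2)COC1=O)C=C | intermediate (not isolated)
11 | (S)-4-benzyl-3-[(2R)-4-oxo-2-{[(3R)-pent-1-en-3-yl]oxy}butanoyl]oxazolidin-2-one | CC[C@@H](O[C@H](CC=O)C(=O)N1[C@@H](Cc2ccccc2)COC1=O)C=C | intermediate
12 | 3-(methoxymethoxy)prop-1-ene | C=CCOCOC | starting material
13 | [(Z)-3-(methoxymethoxy)prop-2-en-1-yl]diisopinocampheylborane (Ipc from (+)-α-pinene) | COCO/C=C\CB([C@@H]1C[C@@H]2C[C@H]([C@H]1C)C2(C)C)[C@@H]1C[C@@H]2C[C@H]([C@H]1C)C2(C)C | intermediate (not isolated)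
14 | (S)-4-benzyl-3-[(2R,4R,5R)-4-hydroxy-5-(methoxymethoxy)-2-{[(3R)-pent-1-en-3-yl]oxy}hept-6-enoyl]oxazolidin-2-one | CC[C@@H](O[C@H](C[C@@H](O)[C@H](OCOC)C=C)C(=O)N1[C@@H](Cc2ccccc2)COC1=O)C=C | intermediate (not isolated)
15 | (3R,5R)-5-[(1R)-1-(methoxymethoxy)prop-2-en-1-yl]-3-{[(3R)-pent-1-en-3-yl]oxy}oxolan-2-one | O=C1O[C@H](C[C@H]1O[C@H](CC)C=C)[C@H](OCOC)C=C | intermediate
16 | (3R,5R)-5-[(1R)-1-hydroxyprop-2-en-1-yl]-3-{[(3R)-pent-1-en-3-yl]oxy}oxolan-2-one | O=C1O[C@H](C[C@H]1O[C@H](CC)C=C)[C@H](O)C=C | intermediate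
17 | (2R,4R,5R)-4,5-dihydroxy-N-methoxy-N-methyl-2-{[(3R)-pent-1-en-3-yl]oxy}hept-6-enamide | CON(C)C(=O)[C@@H](C[C@@H](O)[C@H](O)C=C)O[C@H](CC)C=C | intermediate
18 | (3R,4R,6R)-7-[methoxy(methyl)amino]-7-oxo-6-{[(3R)-pent-1-en-3-yl]oxy}hept-1-ene-3,4-diyl diacetate | CON(C)C(=O)[C@@H](C[C@@H](OC(C)=O)[C@H](OC(C)=O)C=C)O[C@H](CC)C=C | intermediate
19 | (2R,4R,5R,8R,Z)-8-ethyl-2-[methoxy(methyl)carbamoyl]-3,4,5,8-tetrahydro-2H-oxocine-4,5-diyl diacetate | CON(C)C(=O)[C@H]1C[C@@H](OC(C)=O)[C@H](OC(C)=O)/C=C\[C@@H](CC)O1 | intermediate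
20 | (2R,4R,5R,8R,Z)-8-ethyl-2-formyl-3,4,5,8-tetrahydro-2H-oxocine-4,5-diyl diacetate | O=C[C@H]1C[C@@H](OC(C)=O)[C@H](OC(C)=O)/C=C\[C@@H](CC)O1 | intermediate
21 | (−)-B-allyldiisopinocampheylborane (Ipc from (+)-α-pinene) | C=CCB([C@@H]1C[C@@H]2C[C@H]([C@H]1C)C2(C)C)[C@@H]1C[C@@H]2C[C@H]([C@H]1C)C2(C)C | starting material
22 | (2R,4R,5R,8R,Z)-8-ethyl-2-[(1S)-1-hydroxybut-3-en-1-yl]-3,4,5,8-tetrahydro-2H-oxocine-4,5-diyl diacetate | C=CC[C@H](O)[C@H]1C[C@@H](OC(C)=O)[C@H](OC(C)=O)/C=C\[C@@H](CC)O1 | intermediate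
23 | (2R,4R,5R,8R,Z)-2-[(1R)-1-chlorobut-3-en-1-yl]-8-ethyl-3,4,5,8-tetrahydro-2H-oxocine-4,5-diyl diacetate | C=CC[C@@H](Cl)[C@H]1C[C@@H](OC(C)=O)[C@H](OC(C)=O)/C=C\[C@@H](CC)O1 | intermediate
24 | ethynyltri(propan-2-yl)silane | C#C[Si](C(C)C)(C(C)C)C(C)C | starting material
25 | bromoethene | C=CBr | starting material
26 | (but-3-en-1-yn-1-yl)tri(propan-2-yl)silane | C=CC#C[Si](C(C)C)(C(C)C)C(C)C | intermediate
27 | (2R,4R,5R,8R,Z)-2-[(1R,3Z)-1-chloro-6-[tri(propan-2-yl)silyl]hex-3-en-5-yn-1-yl]-8-ethyl-3,4,5,8-tetrahydro-2H-oxocine-4,5-diyl diacetate | CC(C)[Si](C(C)C)(C(C)C)C#C/C=C\C[C@@H](Cl)[C@H]1C[C@@H](OC(C)=O)[C@H](OC(C)=O)/C=C\[C@@H](CC)O1 | intermediate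
28 | (2R,4R,5R,8R,Z)-2-[(1R,3Z)-1-chlorohex-3-en-5-yn-1-yl]-8-ethyl-3,4,5,8-tetrahydro-2H-oxocine-4,5-diyl diacetate | C#C/C=C\C[C@@H](Cl)[C@H]1C[C@@H](OC(C)=O)[C@H](OC(C)=O)/C=C\[C@@H](CC)O1 | target

## Step count and risk

Total step count: 15. Longest linear sequence: 14 steps (steps 1–12, 14 and 15; step 13 makes the enyne partner).

**Step 5 (alkoxyallylboration/lactonisation).** Aldehyde 11 has an acidic imide α-hydrogen and a β-alkoxy group, so elimination or an unclean cascade is possible. The fallback removes the imide before the carbon–carbon bond formation and gives up the lactone relay. It sets out from 9: MeNH(OMe)·HCl/AlMe3 gives the prenylated Weinreb amide F1, ozonolysis as in step 4 gives the less acidic amide aldehyde F2, and the same alkoxyallylborane 13 gives the stable hydroxy amide F3. ZnBr2/n-PrSH (CH2Cl2, rt) then removes the methoxymethyl group and the route is rejoined at 17.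

**Step 9 (ring-closing metathesis).** The acyclic diene 18 may oligomerise instead of closing the eight-membered ring. The fallback closes the ring on the lactone as a conformational template. It sets out from 15: the same ruthenium catalyst (CH2Cl2, 2 mM, 40 °C) gives the bridged bicyclic lactone F4, Me2BBr gives the bridged hydroxy lactone F5, and Weinreb aminolysis as in step 7 gives the oxocene diol amide F6. Acetylation as in step 8 rejoins the route at 19.

**Step 14 (enyne cross-metathesis).** The Z/E ratio may be poor or the catalyst may engage the ring alkene. The fallback builds the enyne by carbonyl olefination and moves the chlorination to the end. It sets out from 22: OsO4 (cat.)/NaIO4/2,6-lutidine in dioxane/H2O cleaves the terminal alkene through the triol F7 to the β-hydroxy aldehyde F8. Peterson-type olefination with lithiated 1,3-bis(triisopropylsilyl)propyne (n-BuLi, THF, −78 °C) gives the (Z)-enyne alcohol F9. Chlorination as in step 12 (CCl4, P(n-C8H17)3) rejoins the route at 27.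

## Further compounds

F1 | step 5 | (2R)-N-methoxy-N,5-dimethyl-2-{[(3R)-pent-1-en-3-yl]oxy}hex-4-enamide | CON(C)C(=O)[C@@H](CC=C(C)C)O[C@H](CC)C=C
F2 | step 5 | (2R)-N-methoxy-N-methyl-4-oxo-2-{[(3R)-pent-1-en-3-yl]oxy}butanamide | CON(C)C(=O)[C@@H](CC=O)O[C@H](CC)C=C
F3 | step 5 | (2R,4R,5R)-4-hydroxy-N-methoxy-5-(methoxymethoxy)-N-methyl-2-{[(3R)-pent-1-en-3-yl]oxy}hept-6-enamide | CON(C)C(=O)[C@@H](C[C@@H](O)[C@H](OCOC)C=C)O[C@H](CC)C=C
F4 | step 9 | (1R,3R,6R,7R,4Z)-3-ethyl-6-(methoxymethoxy)-2,8-dioxabicyclo[5.2.1]dec-4-en-9-one | O=C1O[C@@H]2C[C@H]1O[C@H](CC)/C=C\[C@H]2OCOC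
F5 | step 9 | (1R,3R,6R,7R,4Z)-3-ethyl-6-hydroxy-2,8-dioxabicyclo[5.2.1]dec-4-en-9-one | O=C1O[C@@H]2C[C@H]1O[C@H](CC)/C=C\[C@H]2O
F6 | step 9 | (2R,4R,5R,8R,Z)-8-ethyl-4,5-dihydroxy-N-methoxy-N-methyl-3,4,5,8-tetrahydro-2H-oxocine-2-carboxamide | CON(C)C(=O)[C@H]1C[C@@H](O)[C@H](O)/C=C\[C@@H](CC)O1
F7 | step 14 | (2R,4R,5R,8R,Z)-8-ethyl-2-[(1S)-1,3,4-trihydroxybutyl]-3,4,5,8-tetrahydro-2H-oxocine-4,5-diyl diacetate (C3′ epimers) | OCC(O)C[C@H](O)[C@H]1C[C@@H](OC(C)=O)[C@H](OC(C)=O)/C=C\[C@@H](CC)O1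
F8 | step 14 | (2R,4R,5R,8R,Z)-8-ethyl-2-[(1S)-1-hydroxy-3-oxopropyl]-3,4,5,8-tetrahydro-2H-oxocine-4,5-diyl diacetate | O=CC[C@H](O)[C@H]1C[C@@H](OC(C)=O)[C@H](OC(C)=O)/C=C\[C@@H](CC)O1
F9 | step 14 | (2R,4R,5R,8R,Z)-8-ethyl-2-[(1S,3Z)-1-hydroxy-6-[tri(propan-2-yl)silyl]hex-3-en-5-yn-1-yl]-3,4,5,8-tetrahydro-2H-oxocine-4,5-diyl diacetate | CC(C)[Si](C(C)C)(C(C)C)C#C/C=C\C[C@H](O)[C@H]1C[C@@H](OC(C)=O)[C@H](OC(C)=O)/C=C\[C@@H](CC)O1
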